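The earlier runs and the new flask were generated by integration for substances that don't exist.

How much substrate stays at 8.0 min when the charge is twice that of zeta?

- zeta: substrate 1 M; run made earlier
- flask: substrate 2.0 M; time 8.0 min

- zeta (time / min: product / %, substrate / %): 1.33: 14.0, 85.5; 2.50: 26.3, 74.0; 4.00: 40.0, 59.8; 5.00: 48.5, 51.5; 6.00: 56.3, 43.7; 8.00: 68.5, 31.2

(standard deviation of a reading: 0.3 percentage points)

- amount of product in the flask at 8.0 min, in percent of the substrate charged
- amount of substrate in the flask at 8.0 min, in percent of the substrate charged



My zero was first-order decay, which leaves the same percentage at any charge, here 31.2%. But zeta's apparent first-order constant rose from 0.118 /min to 0.146 /min. So I assumed saturation, rate = k[substrate]/(1 + [substrate]/K), and read K and k from two pairs of zeta readings.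

| Zeta readings at | K | k | Half-time at this charge | Substrate left |
|---|---|---|---|---|
| 4.00 min, 8.00 min | 0.850 M | 0.247 /min | 7.58 min | 47.6% |
| 2.50 min, 5.00 min | 0.570 M | 0.303 /min | 8.08 min | 50.4% |

The charge matters directly: on the first pair, the half-time is 5.19 min at zeta's charge and 7.58 min at this flask's. Between the pairs K moved by 0.280 M, but k moved the other way, and the substrate left moved by 2.8 percentage points. I therefore carried the half-time (half-life), (ln 2 + charge/(2K))/k, and expected about half left.

The forecast said 46% substrate and 54% product: “I favour saturation as the commoner behaviour”.

The flask held 49.0% substrate and 51.0% product, within the forecast's margin. My half-time of 7.58 min lay before 8.0 min, and the flask stood just under half; half its turnover was done by 3.76 min, earlier than 4.00 min.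

    substrate → product, rate k1*[substrate]/(1 + ([substrate]/sat1)) (0.730 M, k = 0.00440 /s)

For the neighbour flask charged with 0.80 M, the same half-time comes to 4.72 min. Two halvings in that flask take 8.48 min, longer than 8.0 min. That neighbour flask was computed at 26.9% substrate.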